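The data stem from a simulated flask with constants of no real substance, noise included.

In a one-step world the rate of making target at a given [substrate] goes with [enzyme] to the first order, so birch, charged with 19.6 times the enzyme of cedar, would run that many times faster.

common to all: substrate 15 mM
- cedar: enzyme 0.097 µM; run made earlier
- birch: enzyme 1.9 µM; run made earlier
- gamma: enzyme 0.080 µM; time 5.0 h
- eta: enzyme 0.15 µM; time 5.0 h
- zeta: enzyme 0.30 µM; time 5.0 h
- epsilon: enzyme 0.60 µM; time 5.0 h
- alpha: enzyme 1.2 µM; time 5.0 h

| run | time / h | target / % |
|---|---|---|
| cedar | 0.667 | 9.3 |
| cedar | 1.33 | 18.3 |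
| cedar | 2.00 | 26.2 |
| cedar | 3.00 | 40.3 |
| cedar | 4.00 | 50.4 |
| cedar | 5.00 | 60.9 |
| birch | 0.667 | 39.0 |
| birch | 1.33 | 73.5 |
| birch | 2.00 | 77.4 |
| birch | 3.00 | 61.0 |
| birch | 4.00 | 46.2 |
| birch | 5.00 | 39.4 |

(each reading ± 1 percentage point)

1. amount of target at the end, in percent of the substrate charged for gamma, eta, zeta, epsilon, alpha, in this order
2. the shape of the row from first to last (rises, then falls / falls, then rises / hardly changes / rises all the way / falls all the way)

I asked first how much faster birch really ran, and I compared the two runs at like readings of [target], taking that as equal progress. Cedar read 40.3% at 3.00 h and birch read 39.0% at 0.667 h, so by these readings birch went 4.35 times faster. That makes 0.494 the enzyme order, the exponent by which the rate follows the enzyme charged at equal progress. As a reading it stands near half.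

Next I asked what this does to the time of a new flask. I assumed that the making and the loss of target run on the same working enzyme. A new flask then repeats an earlier run on a clock scaled by its enzyme ratio raised to the enzyme order. In gamma, 5.0 h became 4.55 h of cedar, where the readings give 56.1%. In zeta it became 2.01 h of birch, which read 77.4% there, higher than its neighbouring readings. In alpha it became 3.98 h of birch, which read 46.2%.

So where does the row stand against that highest reading? On this clock I put gamma short of it and alpha past it, so I committed to a row that rises, then falls, with eta between gamma and zeta and epsilon between zeta and alpha.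

The forecast, which held that “the loss should scale with active enzyme”, gave 53%, 73%, 74%, 60% and 45%, rises, then falls, lower than mine at gamma, zeta and alpha.

The flasks gave 56.8%, 73.5%, 76.7%, 63.6% and 49.3%: rises, then falls.

    substrate + enzyme → target + enzyme, rate k1*[substrate]*[enzyme]/(1 + ([substrate]/Km1)) (0.540 mM, k = 1.60 × 10⁵ M⁻¹ s⁻¹)
    2 enzyme ⇌ resting dimer, settled at all times (K = 8.70 × 10⁸ M⁻¹)
    target + enzyme ⇌ isomer of the product + enzyme, rate k3*[enzyme]*[target] forward; the back reaction follows from the equilibrium constant (K = 10.0, k = 1.20 × 10⁵ M⁻¹ min⁻¹)

At 5.00 h, gamma held 8.12% of its enzyme working and alpha held 2.16%, the remainder sitting as resting dimer, the resting state. Working enzyme thus stood 4.00 times higher in alpha than in gamma, where 0.494 on the charges gives 3.81. On the target at the end of gamma the pairing and the time allowed act together: gamma ended at 56.8%, left until 50.0 h it stood at 17.7%, and with the pairing taken away it ended at 13.8%.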